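**Retrosynthetic overview**
- Last operation: one hydrogenolysis removes 13 benzyl ethers and the two C8 bromine caps.
- Interflavan C4–C6 bond: an 8-bromo-capped 4β-alkoxy-epicatechin cation precursor meets an 8-bromo-capped epigallocatechin digallate. In that nucleophile, C6 is the only open ring A position.
- Key disconnection: both galloyl ester C–O bonds (O3 and O3') of the lower unit are made in one operation. Acylative opening of a ring B diphenylmethylene ketal decides O3' against O4'.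
- Upper unit: the C4–O bond comes from DDQ oxidation of benzylated epicatechin.
- Rings: no ring of the target is built, since all come from epicatechin, epigallocatechin and gallic acid. Only a temporary dioxole on ring B is closed (step 4) and opened (step 6).

Assumption: (−)-epicatechin, (−)-epigallocatechin and 3,4,5-tris(benzyloxy)benzoic acid are bought, the two catechins as the natural single enantiomers.

**Step 1**
Reactants: 1 (−)-epicatechin
Product: 2 5,7,3',4'-tetra-O-benzyl-(−)-epicatechin (2R,3R; 3-OH free)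
Conditions: BnBr (4.4 equiv), K2CO3 (5 equiv), DMF, Ar, 0 °C to rt
Reagents that add atoms: benzyl bromide, BrCc1ccccc1
Why: Williamson ether synthesis in which only the four phenols are ionised by K2CO3, so the secondary 3-OH stays free and C2/C3 are untouched at room temperature.

**Step 2**
Reactants: 2 5,7,3',4'-tetra-O-benzyl-(−)-epicatechin
Product: 3 4β-(2-ethoxyethoxy)-5,7,3',4'-tetra-O-benzylepicatechin (2,3-cis-3,4-trans)
Conditions: DDQ (2 equiv), 2-ethoxyethanol (6 equiv), CH2Cl2, rt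
Reagents that add atoms: 2-ethoxyethanol, CCOCCO
Why: DDQ benzylic oxidation (hydride abstraction) gives the ring A-stabilised flavan-4-yl cation, which the alcohol captures on the face anti to the 2-aryl and 3-OH groups, so only the 4β ether forms.

**Step 3**
Reactants: 3 4β-(2-ethoxyethoxy)-5,7,3',4'-tetra-O-benzylepicatechin
Product: 4 8-bromo-4β-(2-ethoxyethoxy)-5,7,3',4'-tetra-O-benzylepicatechin
Conditions: NBS (1.0 equiv), CH2Cl2, −78 to 0 °C
Reagents that add atoms: N-bromosuccinimide, O=C1CCC(=O)N1Br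
Why: Electrophilic aromatic bromination takes the most reactive ring A position of 5,7-di-O-benzyl flavans (C8), and this cap later stops self-condensation of the electrophile through C8.

**Step 4**
Reactants: 5 (−)-epigallocatechin
Product: 7 5,7,5'-tri-O-benzyl-3',4'-O-diphenylmethylene-(−)-epigallocatechin (2R,3R; 3-OH free), via ring B ketal 6 (not isolated)
Conditions: Ph2CCl2 (1.1 equiv), K2CO3 (6 equiv), MeCN/DMF 1:1, Ar, rt; then BnBr (3.5 equiv), 40 °C
Reagents that add atoms: dichlorodiphenylmethane, ClC(Cl)(c1ccccc1)c1ccccc1; benzyl bromide, BrCc1ccccc1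
Why: Double substitution on Ph2CCl2 can close a five-membered ketal only across two vicinal ring B oxygens, which also ties up the 4'-phenoxide needed for C2 epimerisation, and the following Williamson benzylation in the same base caps the three remaining phenols.

**Step 5**
Reactants: 7 5,7,5'-tri-O-benzyl-3',4'-O-diphenylmethylene-(−)-epigallocatechin
Product: 8 8-bromo-5,7,5'-tri-O-benzyl-3',4'-O-diphenylmethylene-epigallocatechin
Conditions: NBS (1.0 equiv), CH2Cl2, −78 to 0 °C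
Reagents that add atoms: N-bromosuccinimide, O=C1CCC(=O)N1Br
Why: Electrophilic aromatic bromination goes to C8 because ring A, with three mutually meta oxygens, far outruns ring B, and this leaves C6 as the only nucleophilic ring A carbon.

**Step 6**
Reactants: 8 8-bromo-5,7,5'-tri-O-benzyl-3',4'-O-diphenylmethylene-epigallocatechin; 9 3,4,5-tris(benzyloxy)benzoic acid (2.2 equiv)
Product: 12 8-bromo-5,7,5'-tri-O-benzylepigallocatechin 3,3'-bis-O-[3,4,5-tris(benzyloxy)benzoate] (4'-OH free), via acid chloride 10 (not isolated), via chlorodiphenylmethyl ether 11 (not isolated)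
Conditions: 9, (COCl)2, cat. DMF, CH2Cl2, rt, evaporate; then 8, Zn(OTf)2 (10 mol%), 2,6-di-tert-butyl-4-methylpyridine (1.2 equiv), 4 Å MS, CH2Cl2/MeCN 9:1, 0 °C to rt; then pH 6 phosphate buffer/THF
Reagents that add atoms: none
Why: Proposed new method: Zn(OTf)2 acylates the free 3-OH with 10 in the usual Lewis acid-catalysed way and, new for a catechol diphenylmethylene ketal, reversibly ionises the dioxole to a zinc aryloxide plus a diaryl-stabilised oxocarbenium ion, of which the O3' aryloxide (better leaving group, no ortho substituent) is trapped irreversibly by 10 while chloride caps the carbenium ion as the O4' chlorodiphenylmethyl ether 11, so that O4' (flanked by OBn) stays masked against over-acylation until the buffered quench releases benzophenone; the closest known reaction type is the zinc salt-catalysed exchange of dialkyl acetals with acid halides to give an ester and an alpha-halo ether, and no stereocentre is touched.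

**Step 7**
Reactants: 4 8-bromo-4β-(2-ethoxyethoxy)-5,7,3',4'-tetra-O-benzylepicatechin (1.0 equiv, added slowly); 12 8-bromo-5,7,5'-tri-O-benzylepigallocatechin 3,3'-bis-O-[3,4,5-tris(benzyloxy)benzoate] (1.5 equiv)
Product: 13 8-bromo-5,7,3',4'-tetra-O-benzylepicatechin-(4β→6)-8-bromo-5,7,5'-tri-O-benzylepigallocatechin 3,3'-bis-O-[3,4,5-tris(benzyloxy)benzoate]
Conditions: TMSOTf (0.3 equiv), 4 Å MS, CH2Cl2, −78 to −30 °C; aq. NaHCO3
Reagents that add atoms: none
Why: Lewis acid-catalysed Friedel-Crafts flavanylation (SN1) in which the C4 cation from 4 is attacked by the only free ring A carbon of 12 (C6) on the face anti to the 2-aryl and 3-OH groups, which sets C4 as 4β (3,4-trans), while the C8 cap, slow addition and excess 12 suppress self-condensation of 4.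

**Step 8**
Reactants: 13 protected (4β→6) dimer
Product: 14 epicatechin-(4β→6)-epigallocatechin 3,3'-di-O-gallate (target)
Conditions: H2 (1 atm), 20% Pd(OH)2/C, THF/MeOH/H2O 20:20:1, rt; filter under Ar, Sephadex LH-20
Reagents that add atoms: none
Why: Catalytic hydrogenolysis cleaves all 13 benzyl ethers and hydrodebrominates both aryl bromides under neutral to slightly acidic conditions, so both esters, the pyran rings, the interflavan bond and all five stereocentres survive and 3' to 4' acyl migration is not triggered.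

**Compound list**
1 | (−)-epicatechin | Oc1ccc([C@H]2Oc3cc(O)cc(O)c3C[C@H]2O)cc1O | starting material
2 | 5,7,3',4'-tetra-O-benzyl-(−)-epicatechin | C(Oc1ccc([C@H]2Oc3cc(OCc4ccccc4)cc(OCc4ccccc4)c3C[C@H]2O)cc1OCc1ccccc1)c1ccccc1 | intermediate
3 | 4β-(2-ethoxyethoxy)-5,7,3',4'-tetra-O-benzylepicatechin | CCOCCO[C@H]1c2c(OCc3ccccc3)cc(OCc3ccccc3)cc2O[C@H](c2ccc(OCc3ccccc3)c(OCc3ccccc3)c2)[C@@H]1O | intermediate
4 | 8-bromo-4β-(2-ethoxyethoxy)-5,7,3',4'-tetra-O-benzylepicatechin | CCOCCO[C@H]1c2c(OCc3ccccc3)cc(OCc3ccccc3)c(Br)c2O[C@H](c2ccc(OCc3ccccc3)c(OCc3ccccc3)c2)[C@@H]1O | intermediate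
5 | (−)-epigallocatechin | Oc1cc([C@H]2Oc3cc(O)cc(O)c3C[C@H]2O)cc(O)c1O | starting material
6 | 3',4'-O-diphenylmethylene-(−)-epigallocatechin | Oc1cc([C@H]2Oc3cc(O)cc(O)c3C[C@H]2O)cc2OC(c3ccccc3)(c3ccccc3)Oc12 | intermediate
7 | 5,7,5'-tri-O-benzyl-3',4'-O-diphenylmethylene-(−)-epigallocatechin | C(Oc1cc([C@H]2Oc3cc(OCc4ccccc4)cc(OCc4ccccc4)c3C[C@H]2O)cc2OC(c3ccccc3)(c3ccccc3)Oc12)c1ccccc1 | intermediate
8 | 8-bromo-5,7,5'-tri-O-benzyl-3',4'-O-diphenylmethylene-epigallocatechin | C(Oc1cc([C@H]2Oc3c(Br)c(OCc4ccccc4)cc(OCc4ccccc4)c3C[C@H]2O)cc2OC(c3ccccc3)(c3ccccc3)Oc12)c1ccccc1 | intermediate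
9 | 3,4,5-tris(benzyloxy)benzoic acid | OC(=O)c1cc(OCc2ccccc2)c(OCc2ccccc2)c(OCc2ccccc2)c1 | starting material
10 | 3,4,5-tris(benzyloxy)benzoyl chloride | ClC(=O)c1cc(OCc2ccccc2)c(OCc2ccccc2)c(OCc2ccccc2)c1 | intermediate
11 | 8-bromo-5,7,5'-tri-O-benzyl-4'-O-(chlorodiphenylmethyl)epigallocatechin 3,3'-bis-O-[3,4,5-tris(benzyloxy)benzoate] | O=C(Oc1cc([C@H]2Oc3c(Br)c(OCc4ccccc4)cc(OCc4ccccc4)c3C[C@H]2OC(=O)c2cc(OCc3ccccc3)c(OCc3ccccc3)c(OCc3ccccc3)c2)cc(OCc2ccccc2)c1OC(Cl)(c1ccccc1)c1ccccc1)c1cc(OCc2ccccc2)c(OCc2ccccc2)c(OCc2ccccc2)c1 | intermediate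
12 | 8-bromo-5,7,5'-tri-O-benzylepigallocatechin 3,3'-bis-O-[3,4,5-tris(benzyloxy)benzoate] (4'-OH free) | O=C(Oc1cc([C@H]2Oc3c(Br)c(OCc4ccccc4)cc(OCc4ccccc4)c3C[C@H]2OC(=O)c2cc(OCc3ccccc3)c(OCc3ccccc3)c(OCc3ccccc3)c2)cc(OCc2ccccc2)c1O)c1cc(OCc2ccccc2)c(OCc2ccccc2)c(OCc2ccccc2)c1 | intermediate
13 | 8-bromo-5,7,3',4'-tetra-O-benzylepicatechin-(4β→6)-8-bromo-5,7,5'-tri-O-benzylepigallocatechin 3,3'-bis-O-[3,4,5-tris(benzyloxy)benzoate] | O=C(Oc1cc([C@H]2Oc3c(Br)c(OCc4ccccc4)c([C@H]4c5c(OCc6ccccc6)cc(OCc6ccccc6)c(Br)c5O[C@H](c5ccc(OCc6ccccc6)c(OCc6ccccc6)c5)[C@@H]4O)c(OCc4ccccc4)c3C[C@H]2OC(=O)c2cc(OCc3ccccc3)c(OCc3ccccc3)c(OCc3ccccc3)c2)cc(OCc2ccccc2)c1O)c1cc(OCc2ccccc2)c(OCc2ccccc2)c(OCc2ccccc2)c1 | intermediate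
14 | epicatechin-(4β→6)-epigallocatechin 3,3'-di-O-gallate (upper unit 2R,3R,4S; lower unit 2R,3R) | O=C(Oc1cc([C@H]2Oc3cc(O)c([C@H]4c5c(O)cc(O)cc5O[C@H](c5ccc(O)c(O)c5)[C@@H]4O)c(O)c3C[C@H]2OC(=O)c2cc(O)c(O)c(O)c2)cc(O)c1O)c1cc(O)c(O)c(O)c1 | target

**Step count and risks**

Total step count: 8. Longest linear sequence: 5 (steps 1, 2, 3, 7, 8 or steps 4, 5, 6, 7, 8).

**Step 6 (new acylative ketal opening).** The ketal may not ionise under Zn(OTf)2, or O4' may compete with O3'.
- The fallback uses known chemistry, sets out from 8 and comes back at 12.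
- First, the 3-OH alone is esterified with 10 (Et3N, DMAP, CH2Cl2, rt), and the ketal is inert to this. The product is 8-bromo-5,7,5'-tri-O-benzyl-3',4'-O-diphenylmethylene-epigallocatechin 3-O-[3,4,5-tris(benzyloxy)benzoate] F1.
- Second, the ketal is hydrolysed (AcOH/H2O 4:1, 80 °C) to the catechol 8-bromo-5,7,5'-tri-O-benzylepigallocatechin 3-O-[3,4,5-tris(benzyloxy)benzoate] F2.
- Third, 1.0 equiv of 10 with 2,4,6-collidine in CH2Cl2 at −40 °C acylates the unhindered 3'-OH ahead of the 4'-OH, which is flanked by OBn. This gives 12.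

**Step 7 (attack by the sluggish C6 position).** Self-condensation of 4 through its own C6, or decomposition before coupling, is possible.
- The fallback sets out from 4 and comes back at 13. It replaces hard-acid activation of a C4–O group by thiophilic activation of a C4–S group.
- 4 is treated with 2-mercaptobenzothiazole and AlMe3 (CH2Cl2, 0 °C to rt). This gives 8-bromo-4β-(benzothiazol-2-ylthio)-5,7,3',4'-tetra-O-benzylepicatechin F3.
- F3 is stable in the presence of 12 until AgBF4 (THF, 0 °C) releases the cation irreversibly, and C6 of 12 then captures it to give 13.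

**Step 8 (13 benzyl groups and two bromides next to a migration-prone aryl ester).** Stalled hydrogenolysis or acyl migration on long exposure is possible.
- The fallback sets out from 13 and comes back at 14. It separates the two tasks and avoids a heterogeneous catalyst.
- Radical hydrodebromination (Bu3SnH, AIBN, toluene, 80 °C) gives 5,7,3',4'-tetra-O-benzylepicatechin-(4β→6)-5,7,5'-tri-O-benzylepigallocatechin 3,3'-bis-O-[3,4,5-tris(benzyloxy)benzoate] F4.
- Lewis acid debenzylation with a cation scavenger (BCl3, pentamethylbenzene, CH2Cl2, −78 °C) then gives 14.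

**Further compounds**
F1 | step 6 | 8-bromo-5,7,5'-tri-O-benzyl-3',4'-O-diphenylmethylene-epigallocatechin 3-O-[3,4,5-tris(benzyloxy)benzoate] | C(Oc1cc([C@H]2Oc3c(Br)c(OCc4ccccc4)cc(OCc4ccccc4)c3C[C@H]2OC(=O)c2cc(OCc3ccccc3)c(OCc3ccccc3)c(OCc3ccccc3)c2)cc2OC(c3ccccc3)(c3ccccc3)Oc12)c1ccccc1
F2 | step 6 | 8-bromo-5,7,5'-tri-O-benzylepigallocatechin 3-O-[3,4,5-tris(benzyloxy)benzoate] | Oc1cc([C@H]2Oc3c(Br)c(OCc4ccccc4)cc(OCc4ccccc4)c3C[C@H]2OC(=O)c2cc(OCc3ccccc3)c(OCc3ccccc3)c(OCc3ccccc3)c2)cc(OCc2ccccc2)c1O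
F3 | step 7 | 8-bromo-4β-(benzothiazol-2-ylthio)-5,7,3',4'-tetra-O-benzylepicatechin | c1ccc2sc(S[C@H]3c4c(OCc5ccccc5)cc(OCc5ccccc5)c(Br)c4O[C@H](c4ccc(OCc5ccccc5)c(OCc5ccccc5)c4)[C@@H]3O)nc2c1
F4 | step 8 | 5,7,3',4'-tetra-O-benzylepicatechin-(4β→6)-5,7,5'-tri-O-benzylepigallocatechin 3,3'-bis-O-[3,4,5-tris(benzyloxy)benzoate] | O=C(Oc1cc([C@H]2Oc3cc(OCc4ccccc4)c([C@H]4c5c(OCc6ccccc6)cc(OCc6ccccc6)cc5O[C@H](c5ccc(OCc6ccccc6)c(OCc6ccccc6)c5)[C@@H]4O)c(OCc4ccccc4)c3C[C@H]2OC(=O)c2cc(OCc3ccccc3)c(OCc3ccccc3)c(OCc3ccccc3)c2)cc(OCc2ccccc2)c1O)c1cc(OCc2ccccc2)c(OCc2ccccc2)c(OCc2ccccc2)c1
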